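The route rests on the bond between C3 of the dihydrobenzofuran fused to ring A and ring B: because C3 carries two aryl rings (A and B), it can be assembled as a diaryl carbene carbon. The aryl Grignard of an enantiopure bis(dihydrobenzofuran) (rings B to D) adds to a 2-bromo-6-(4-methoxybenzyloxy)benzonitrile and hydrazine exchange gives, in one flask, the diaryl hydrazone, with O1–C2–aryl hidden in the benzyl ether 1,5 to C3. A chiral rhodium carbene C–H insertion then closes the ring and sets C3; the same nitrile builds all three rings. Global demethylation equilibrates the three C2 centres to trans, and a Suzuki coupling adds the hydroxystyryl arm.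

Key step: step 9

Assumption: Rh2(R-PTAD)4 (dirhodium tetrakis[(R)-(1-adamantyl)(N-phthalimido)acetate]) is taken as the catalyst enantiomer that gives the 3R ring, and the insertion is taken to give the cis ring kinetically; if the first ring (12) shows the opposite sense, the two catalyst enantiomers are exchanged in steps 6, 8 and 10.

Labels used below: ring A carries the styryl arm, rings B and C follow along the chain, ring D is the 3,5-dioxygenated phenyl end group. "Furan ring A, B or C" is the dihydrobenzofuran fused to ring A, B or C, numbered O1, C2 (bearing the 4-oxyphenyl group), C3, with the bromine or the next unit on C4.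

Step 1
Reactants: 1 1-bromo-3,5-dimethoxybenzene
Product: 2 2-bromo-4,6-dimethoxybenzaldehyde
Conditions: POCl3, DMF, 0 → 90 °C; then aq. NaOAc
Reagents that add atoms: N,N-dimethylformamide CN(C)C=O; water O
Why: Vilsmeier–Haack formylation, in which the chloroiminium ion should attack the ring carbon para to one methoxy group and ortho to the other (next to bromine) rather than the carbon flanked by both methoxy groups.

Step 2
Reactants: 2 2-bromo-4,6-dimethoxybenzaldehyde
Product: 3 2-bromo-6-hydroxy-4-methoxybenzaldehyde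
Conditions: BCl3, CH2Cl2, −78 → 0 °C; aq. work-up
Reagents that add atoms: none
Why: Lewis-acid ether cleavage directed by chelation of boron between the formyl oxygen and the ortho methoxy oxygen, so only the ortho methyl ether should be cut.

Step 3
Reactants: 3 2-bromo-6-hydroxy-4-methoxybenzaldehyde; 4 4-methoxybenzyl chloride
Product: 5 2-bromo-4-methoxy-6-[(4-methoxybenzyl)oxy]benzaldehyde
Conditions: K2CO3, NaI (cat.), DMF, 60 °C
Reagents that add atoms: none
Why: Williamson etherification of the acidic salicylaldehyde-type phenol; this benzyl group is not a protecting group but supplies C2 and its aryl ring for each future dihydrobenzofuran.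

Step 4
Reactants: 5 2-bromo-4-methoxy-6-[(4-methoxybenzyl)oxy]benzaldehyde
Product: 7 2-bromo-4-methoxy-6-[(4-methoxybenzyl)oxy]benzonitrile, via aldoxime 6 (not isolated)
Conditions: NH2OH·HCl, pyridine, 60 °C; then Ac2O, 100 °C
Reagents that add atoms: hydroxylamine hydrochloride NO.Cl
Why: Oxime formation followed by dehydration through the O-acetyl oxime (aldehyde-to-nitrile conversion), which should leave the benzyl ether and the aryl bromide untouched.

Step 5
Reactants: 1 1-bromo-3,5-dimethoxybenzene; 7 2-bromo-4-methoxy-6-[(4-methoxybenzyl)oxy]benzonitrile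
Product: 10 N-unsubstituted hydrazone of (2-bromo-4-methoxy-6-[(4-methoxybenzyl)oxy]phenyl)(3,5-dimethoxyphenyl)methanone, via aryl Grignard 8 (not isolated), via ketimine 9 (not isolated)
Conditions: 1, Mg, LiCl, THF, 25 °C; transfer from excess Mg onto 7, THF/toluene, 70 °C; MeOH; then N2H4·H2O, AcOH, EtOH, 70 °C
Reagents that add atoms: hydrazine hydrate NN.O
Why: Grignard addition to the nitrile stops at the N-magnesio ketimine, and acid-catalysed imine–hydrazine exchange then gives the hydrazone (both nitrogens from hydrazine) without passing through the hindered diaryl ketone.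

Step 6
Reactants: 10 hydrazone from step 5
Product: 12 (2S,3R)-4-bromo-3-(3,5-dimethoxyphenyl)-6-methoxy-2-(4-methoxyphenyl)-2,3-dihydro-1-benzofuran (cis; furan ring C), via diaryldiazomethane 11 (not isolated)
Conditions: MnO2, CH2Cl2, 0 °C; filter; Rh2(R-PTAD)4 (1 mol %), CH2Cl2, 0 → 25 °C
Reagents that add atoms: none
Why: MnO2 dehydrogenates the hydrazone to the diazo compound and the chiral divalent rhodium carboxylate turns it into a donor/donor carbene that inserts 1,5 into the benzylic C–H bond of the ortho O–CH2–aryl ether (intramolecular rhodium-carbene C–H insertion), forming C2–C3 with C3 set as R by the catalyst and C2 cis to it by the insertion geometry.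

Step 7
Reactants: 12 cis furan ring C bromide; 7 2-bromo-4-methoxy-6-[(4-methoxybenzyl)oxy]benzonitrile
Product: 16 N-unsubstituted hydrazone of (2-bromo-4-methoxy-6-[(4-methoxybenzyl)oxy]phenyl)[(2S,3R)-3-(3,5-dimethoxyphenyl)-6-methoxy-2-(4-methoxyphenyl)-2,3-dihydro-1-benzofuran-4-yl]methanone, via aryllithium 13 (not isolated), via aryl Grignard 14 (not isolated), via ketimine 15 (not isolated)
Conditions: 12, t-BuLi (2 equiv), THF, −78 °C; MgBr2·OEt2, −78 → 0 °C; 7, THF/toluene, 70 °C; MeOH; then N2H4·H2O, AcOH, EtOH, 70 °C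
Reagents that add atoms: hydrazine hydrate NN.O
Why: Bromine–lithium exchange, transmetalation to magnesium (so that the aryl bromide of 7 is not exchanged), Grignard addition to the nitrile and imine–hydrazine exchange repeat step 5 on the first ring, whose C2–H and C3–H are not acidic enough to be removed by an aryl magnesium reagent.

Step 8
Reactants: 16 hydrazone from step 7
Product: 18 bis(dihydrobenzofuran) bromide: new furan ring B (2R,3S) cis with bromine on C4; its C3 bears C4 of the (2S,3R) cis furan ring C, via diaryldiazomethane 17 (not isolated)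
Conditions: MnO2, CH2Cl2, 0 °C; filter; Rh2(S-PTAD)4 (2 mol %), CH2Cl2, 0 → 25 °C
Reagents that add atoms: none
Why: The same hydrazone oxidation and rhodium-carbene 1,5 C–H insertion as in step 6, now with the enantiomeric catalyst so that the new C3 is set as S (C2 cis, R), catalyst control being expected to override the neighbouring ring.

Step 9
Reactants: 18 bis(dihydrobenzofuran) bromide; 7 2-bromo-4-methoxy-6-[(4-methoxybenzyl)oxy]benzonitrile
Product: 22 N-unsubstituted hydrazone of (2-bromo-4-methoxy-6-[(4-methoxybenzyl)oxy]phenyl)(aryl)methanone in which aryl is C4 of furan ring B of 18, via aryllithium 19 (not isolated), via aryl Grignard 20 (not isolated), via ketimine 21 (not isolated)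
Conditions: 18, t-BuLi (2 equiv), THF, −78 °C; MgBr2·OEt2, −78 → 0 °C; 7 (1.2 equiv), THF/toluene, 70 °C; MeOH; then N2H4·H2O, AcOH, EtOH, 70 °C
Reagents that add atoms: hydrazine hydrate NN.O
Why: Bromine–lithium exchange on 18 and transmetalation give aryl Grignard 20, whose ring B carbon (meta to both ring oxygens, so out of reach of electrophilic substitution) adds to the nitrile carbon of 7, the future C3, and the N-magnesio ketimine resists a second addition; methanol frees ketimine 21, and acid-catalysed imine–hydrazine exchange (addition of hydrazine, loss of ammonia) gives 22 without passing through the tri-ortho-substituted ketone. The closest known reaction types are the Grignard addition to hindered benzonitriles, which gives stable N–H ketimines, and the transimination of N–H ketimines with hydrazine. No ring is closed here: 22 stores furan ring A in open form, with ring A, C3 as the carbene precursor carbon and, in the 4-methoxybenzyl ether on the ortho oxygen, O1, C2 and the C2 aryl group, and step 10 closes it by 1,5 C–H insertion. No new stereocentre is formed, and the four existing ones are not touched because the ring C–H bonds are not deprotonated by an aryl magnesium reagent. The step needs chemoselectivity for C≡N over the aryl bromide of 7 and over displacement of the ortho benzyloxy group: magnesium, unlike lithium, does not exchange with aryl bromides, t-BuLi is consumed before 7 is added, and the linear nitrile is the least hindered electrophilic site.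

Step 10
Reactants: 22 hydrazone from step 9
Product: 24 tris(dihydrobenzofuran) bromide with three cis rings: new furan ring A (2S,3R) with bromine on C4; furan ring B (2R,3S); furan ring C (2S,3R), via diaryldiazomethane 23 (not isolated)
Conditions: MnO2, CH2Cl2, 0 °C; filter; Rh2(R-PTAD)4 (2 mol %), CH2Cl2, 0 → 40 °C
Reagents that add atoms: none
Why: MnO2 dehydrogenation and rhodium-carbene 1,5 insertion into the benzylic C–H of the O–CH2–aryl ether close furan ring A through the C2–C3 bond, and the chiral divalent rhodium carboxylate should set C3 as R (C2 cis, S) against the four remote stereocentres.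

Step 11
Reactants: 24 tris(dihydrobenzofuran) bromide
Product: 25 all-trans nonaphenol bromide (the target with bromine in place of the hydroxystyryl arm; rings A/B/C = (2R,3R)/(2S,3S)/(2R,3R))
Conditions: BBr3 (excess), CH2Cl2, −78 → 25 °C; MeOH quench; then HCl (cat.), MeCN/H2O, 40 °C
Reagents that add atoms: none
Why: BBr3 cleaves the nine aryl methyl ethers (Lewis-acid demethylation) and, like the dilute acid that follows, reversibly ionises each C2–O1 bond to a 4-oxybenzyl cation or quinone methide that recloses, so each C2 should settle trans to its untouched C3 (thermodynamic relay), before any acid-sensitive stilbene is present.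

Step 12
Reactants: 26 4-acetoxystyrene; 27 vinylboronic acid pinacol ester
Product: 28 (E)-2-(4-acetoxyphenyl)vinylboronic acid pinacol ester
Conditions: second-generation Grubbs catalyst (5 mol %), CH2Cl2, 40 °C
Reagents that add atoms: none
Why: Olefin cross-metathesis of a styrene with the vinyl boronate, driven by loss of ethene and expected to give the E-alkenyl boronate.

Step 13
Reactants: 25 all-trans nonaphenol bromide; 28 (E)-2-(4-acetoxyphenyl)vinylboronic acid pinacol ester
Product: 30 miyabenol A, via hydroxystyryl boronate 29 (not isolated)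
Conditions: 28, K2CO3, MeOH, 25 °C; then 25, Pd(OAc)2, SPhos, K3PO4, dioxane/H2O, 80 °C, argon; aq. NH4Cl
Reagents that add atoms: none
Why: Methanolysis frees the phenol of the boronate, and Suzuki–Miyaura coupling of the aryl bromide (meta to both ring A oxygens, so little deactivated by phenoxide formation) with the E-alkenyl boronate keeps the alkene geometry and exposes the stilbene to no acid.

Compound list
1 | 1-bromo-3,5-dimethoxybenzene | COc1cc(Br)cc(OC)c1 | starting material
2 | 2-bromo-4,6-dimethoxybenzaldehyde | COc1cc(Br)c(C=O)c(OC)c1 | intermediate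
3 | 2-bromo-6-hydroxy-4-methoxybenzaldehyde | COc1cc(O)c(C=O)c(Br)c1 | intermediate
4 | 4-methoxybenzyl chloride | COc1ccc(CCl)cc1 | starting material
5 | 2-bromo-4-methoxy-6-[(4-methoxybenzyl)oxy]benzaldehyde | COc1ccc(COc2cc(OC)cc(Br)c2C=O)cc1 | intermediate
6 | (E)-aldoxime of 5 | COc1ccc(COc2cc(OC)cc(Br)c2/C=N/O)cc1 | intermediate
7 | 2-bromo-4-methoxy-6-[(4-methoxybenzyl)oxy]benzonitrile | COc1ccc(COc2cc(OC)cc(Br)c2C#N)cc1 | intermediate
8 | (3,5-dimethoxyphenyl)magnesium bromide | COc1cc([Mg]Br)cc(OC)c1 | intermediate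
9 | N–H ketimine: (2-bromo-4-methoxy-6-[(4-methoxybenzyl)oxy]phenyl)(3,5-dimethoxyphenyl)methanimine | COc1ccc(COc2cc(OC)cc(Br)c2C(=N)c2cc(OC)cc(OC)c2)cc1 | intermediate
10 | hydrazone of (2-bromo-4-methoxy-6-[(4-methoxybenzyl)oxy]phenyl)(3,5-dimethoxyphenyl)methanone (C=N isomers) | COc1ccc(COc2cc(OC)cc(Br)c2C(=NN)c2cc(OC)cc(OC)c2)cc1 | intermediate
11 | 2-bromo-1-[diazo(3,5-dimethoxyphenyl)methyl]-5-methoxy-3-[(4-methoxybenzyl)oxy]benzene | COc1ccc(COc2cc(OC)cc(Br)c2C(=[N+]=[N-])c2cc(OC)cc(OC)c2)cc1 | intermediate
12 | (2S,3R)-4-bromo-3-(3,5-dimethoxyphenyl)-6-methoxy-2-(4-methoxyphenyl)-2,3-dihydro-1-benzofuran (cis) | Brc1cc(OC)cc2c1[C@@H](c1cc(OC)cc(OC)c1)[C@@H](c1ccc(OC)cc1)O2 | intermediate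
13 | aryllithium of 12 (Li in place of Br at C4) | [Li]c1cc(OC)cc2c1[C@@H](c1cc(OC)cc(OC)c1)[C@@H](c1ccc(OC)cc1)O2 | intermediate
14 | aryl magnesium bromide of 12 (MgBr at C4) | Br[Mg]c1cc(OC)cc2c1[C@@H](c1cc(OC)cc(OC)c1)[C@@H](c1ccc(OC)cc1)O2 | intermediate
15 | N–H ketimine from 14 and 7 (C=NH between C4 of ring 12 and the bromo benzyloxy aryl ring) | N=C(c1c(Br)cc(OC)cc1OCc1ccc(OC)cc1)c1cc(OC)cc2c1[C@@H](c1cc(OC)cc(OC)c1)[C@@H](c1ccc(OC)cc1)O2 | intermediate
16 | hydrazone of (2-bromo-4-methoxy-6-[(4-methoxybenzyl)oxy]phenyl)[(2S,3R)-3-(3,5-dimethoxyphenyl)-6-methoxy-2-(4-methoxyphenyl)-2,3-dihydro-1-benzofuran-4-yl]methanone | NN=C(c1c(Br)cc(OC)cc1OCc1ccc(OC)cc1)c1cc(OC)cc2c1[C@@H](c1cc(OC)cc(OC)c1)[C@@H](c1ccc(OC)cc1)O2 | intermediate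
17 | diaryldiazomethane from 16 | [N-]=[N+]=C(c1c(Br)cc(OC)cc1OCc1ccc(OC)cc1)c1cc(OC)cc2c1[C@@H](c1cc(OC)cc(OC)c1)[C@@H](c1ccc(OC)cc1)O2 | intermediate
18 | bis(dihydrobenzofuran) bromide: (2R,3S)-4-bromo-6-methoxy-2-(4-methoxyphenyl)-2,3-dihydro-1-benzofuran whose C3 bears the (2S,3R)-3-(3,5-dimethoxyphenyl)-6-methoxy-2-(4-methoxyphenyl)-2,3-dihydro-1-benzofuran-4-yl group (both rings cis) | Brc1cc(OC)cc2c1[C@H](c1cc(OC)cc3c1[C@@H](c1cc(OC)cc(OC)c1)[C@@H](c1ccc(OC)cc1)O3)[C@H](c1ccc(OC)cc1)O2 | intermediate
19 | aryllithium of 18 (Li in place of Br) | [Li]c1cc(OC)cc2c1[C@H](c1cc(OC)cc3c1[C@@H](c1cc(OC)cc(OC)c1)[C@@H](c1ccc(OC)cc1)O3)[C@H](c1ccc(OC)cc1)O2 | intermediate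
20 | aryl magnesium bromide of 18 | Br[Mg]c1cc(OC)cc2c1[C@H](c1cc(OC)cc3c1[C@@H](c1cc(OC)cc(OC)c1)[C@@H](c1ccc(OC)cc1)O3)[C@H](c1ccc(OC)cc1)O2 | intermediate
21 | N–H ketimine from 20 and 7 | N=C(c1c(Br)cc(OC)cc1OCc1ccc(OC)cc1)c1cc(OC)cc2c1[C@H](c1cc(OC)cc3c1[C@@H](c1cc(OC)cc(OC)c1)[C@@H](c1ccc(OC)cc1)O3)[C@H](c1ccc(OC)cc1)O2 | intermediate
22 | hydrazone of the diaryl ketone joining C4 of furan ring B of 18 to the 2-bromo-4-methoxy-6-[(4-methoxybenzyl)oxy]phenyl ring | NN=C(c1c(Br)cc(OC)cc1OCc1ccc(OC)cc1)c1cc(OC)cc2c1[C@H](c1cc(OC)cc3c1[C@@H](c1cc(OC)cc(OC)c1)[C@@H](c1ccc(OC)cc1)O3)[C@H](c1ccc(OC)cc1)O2 | intermediate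
23 | diaryldiazomethane from 22 | [N-]=[N+]=C(c1c(Br)cc(OC)cc1OCc1ccc(OC)cc1)c1cc(OC)cc2c1[C@H](c1cc(OC)cc3c1[C@@H](c1cc(OC)cc(OC)c1)[C@@H](c1ccc(OC)cc1)O3)[C@H](c1ccc(OC)cc1)O2 | intermediate
24 | tris(dihydrobenzofuran) bromide, nonamethyl ether, three cis rings: A (2S,3R), B (2R,3S), C (2S,3R) | Brc1cc(OC)cc2c1[C@@H](c1cc(OC)cc3c1[C@H](c1cc(OC)cc4c1[C@@H](c1cc(OC)cc(OC)c1)[C@@H](c1ccc(OC)cc1)O4)[C@H](c1ccc(OC)cc1)O3)[C@@H](c1ccc(OC)cc1)O2 | intermediate
25 | all-trans nonaphenol bromide: rings A (2R,3R), B (2S,3S), C (2R,3R) | Brc1cc(O)cc2c1[C@@H](c1cc(O)cc3c1[C@H](c1cc(O)cc4c1[C@@H](c1cc(O)cc(O)c1)[C@H](c1ccc(O)cc1)O4)[C@@H](c1ccc(O)cc1)O3)[C@H](c1ccc(O)cc1)O2 | intermediate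
26 | 4-acetoxystyrene | CC(=O)Oc1ccc(C=C)cc1 | starting material
27 | vinylboronic acid pinacol ester | C=CB1OC(C)(C)C(C)(C)O1 | starting material
28 | (E)-2-(4-acetoxyphenyl)vinylboronic acid pinacol ester | CC(=O)Oc1ccc(/C=C/B2OC(C)(C)C(C)(C)O2)cc1 | intermediate
29 | (E)-2-(4-hydroxyphenyl)vinylboronic acid pinacol ester | Oc1ccc(/C=C/B2OC(C)(C)C(C)(C)O2)cc1 | intermediate
30 | miyabenol A | Oc1ccc(/C=C/c2cc(O)cc3c2[C@@H](c2cc(O)cc4c2[C@H](c2cc(O)cc5c2[C@@H](c2cc(O)cc(O)c2)[C@H](c2ccc(O)cc2)O5)[C@@H](c2ccc(O)cc2)O4)[C@H](c2ccc(O)cc2)O3)cc1 | target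

Total step count: 13. Longest linear sequence: 12 steps (steps 1–11 and 13; step 12 is a side branch).

Steps most likely to fail

1. Step 9 (key step). The hindered aryl magnesium may add too slowly to the di-ortho-substituted nitrile, or may displace the ortho benzyloxy group instead. The hydrazine exchange may also stall at the crowded ketimine carbon. Fallback, setting out from 18 (through aryllithium 19) and aldehyde 5 and coming back at 22: aryllithium 19 is added at −78 °C to aldehyde 5, an addition far faster than bromine–lithium exchange with the bromide of 5, to give diaryl carbinol F1 (carbinol epimers). DMP in CH2Cl2 oxidises it to diaryl ketone F2. Forcing condensation (anhydrous N2H4, N2H4·2HCl, DMSO, 100 °C), which methyl and benzyl ethers tolerate, then gives hydrazone 22.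

2. Step 10. The crowded diazo carbon may form the rhodium carbene slowly, so that azine formation takes over. The carbene may also insert into the C2–H bond of the neighbouring furan ring B, and facial selectivity may erode if substrate and catalyst oppose each other. Fallback, setting out from 18 (as Grignard 20), 3 and 4 and coming back at 25: phenol 3 is converted with Boc2O and DMAP (cat.) into aryl tert-butyl carbonate F3. (2R,5R)-2,5-Dimethylthiolane, 4 and NaBF4 give benzylsulfonium salt F4, and KN(SiMe3)2 at −78 °C turns it into sulfonium ylide F5; the sulfide enantiomer is to be confirmed on a model annulation. Grignard 20 adds to the formyl group of F3 at −78 °C. On warming, the magnesium alkoxide takes over the Boc group and loses tert-butyl carbonate to give o-quinone methide F6, whose methide carbon (C3) is attacked by ylide F5. The ring A phenoxide then displaces the sulfide at C2 (5-exo-tet), a [4+1] annulation of sulfur ylides with o-quinone methides that gives trans rings. The product is tris(dihydrobenzofuran) bromide F7, with furan ring A already (2R,3R), and it is carried through step 11 to 25.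

3. Step 11. Ring-opened benzylic cations may be captured by a neighbouring electron-rich ring (Friedel–Crafts closure to a seven-membered ring); demethylation or C2 equilibration may also stay incomplete. Fallback, setting out from 24 and coming back at 25: the methyl ethers are cut by halide attack on magnesium-bound ethers without a strong Lewis acid (MeMgI, excess, solvent-free melt, 150 °C). This gives, after work-up, nonaphenol bromide F8, in which the rings may still be cis. Brief warming with HCl (cat.) in MeCN/H2O then equilibrates the C2 centres through the quinone methides to 25.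

Further compounds
F1 | step 9 | diaryl carbinol from 19 and 5 (carbinol epimers) | OC(c1c(Br)cc(OC)cc1OCc1ccc(OC)cc1)c1cc(OC)cc2c1[C@H](c1cc(OC)cc3c1[C@@H](c1cc(OC)cc(OC)c1)[C@@H](c1ccc(OC)cc1)O3)[C@H](c1ccc(OC)cc1)O2
F2 | step 9 | diaryl ketone from F1 | O=C(c1c(Br)cc(OC)cc1OCc1ccc(OC)cc1)c1cc(OC)cc2c1[C@H](c1cc(OC)cc3c1[C@@H](c1cc(OC)cc(OC)c1)[C@@H](c1ccc(OC)cc1)O3)[C@H](c1ccc(OC)cc1)O2
F3 | step 10 | tert-butyl (3-bromo-2-formyl-5-methoxyphenyl) carbonate | COc1cc(Br)c(C=O)c(OC(=O)OC(C)(C)C)c1
F4 | step 10 | (2R,5R)-1-(4-methoxybenzyl)-2,5-dimethylthiolanium tetrafluoroborate | C[C@@H]1CC[C@@H](C)[S+]1Cc1ccc(OC)cc1.F[B-](F)(F)F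
F5 | step 10 | sulfonium ylide of F4 | C[C@@H]1CC[C@@H](C)[S+]1[CH-]c1ccc(OC)cc1
F6 | step 10 | o-quinone methide of ring A bearing the bis(dihydrobenzofuran) aryl group on the methide carbon | COC1=CC(=O)C(=Cc2cc(OC)cc3c2[C@H](c2cc(OC)cc4c2[C@@H](c2cc(OC)cc(OC)c2)[C@@H](c2ccc(OC)cc2)O4)[C@H](c2ccc(OC)cc2)O3)C(Br)=C1
F7 | step 10 | tris(dihydrobenzofuran) bromide, nonamethyl ether, ring A trans (2R,3R), rings B and C cis | Brc1cc(OC)cc2c1[C@@H](c1cc(OC)cc3c1[C@H](c1cc(OC)cc4c1[C@@H](c1cc(OC)cc(OC)c1)[C@@H](c1ccc(OC)cc1)O4)[C@H](c1ccc(OC)cc1)O3)[C@H](c1ccc(OC)cc1)O2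
F8 | step 11 | nonaphenol bromide with the three rings still cis | Brc1cc(O)cc2c1[C@@H](c1cc(O)cc3c1[C@H](c1cc(O)cc4c1[C@@H](c1cc(O)cc(O)c1)[C@@H](c1ccc(O)cc1)O4)[C@H](c1ccc(O)cc1)O3)[C@@H](c1ccc(O)cc1)O2
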